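The runs were computed with made-up constants; scatter was added.

Amounts of target come first. North-east holds 3.9 % at 2.50 d and 22.0 % at 6.00 d, so time grows 2.40-fold and target 5.64-fold, close to the square. I read that as an induction period: a catalyst waking steadily from the precatalyst. I replace its rising curve by its mean. For a straight rise from zero the mean is half the end value, so the end rate is twice the mean rate, which is target divided by time.

| flask | substrate | other conformer | precatalyst | temperature | remark | time |
|---|---|---|---|---|---|---|
| north-west | 0.12 M | 0.025 M | 1.8 mM | 75 °C | run made earlier |  |
| north-east | 0.19 M | 0.025 M | 1.8 mM | 95 °C | run made earlier |  |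
| summer | 0.25 M | 0.0250 M | 1.8 mM |  | at 110 °C until 40 h, from then on at 80 °C | 2.5 d |
| midnight | 0.25 M | 0.0250 M | 1.8 mM | 110 °C |  | 2.5 d |
| winter | 0.25 M | 0.0250 M | 1.8 mM | 95 °C |  | 2.5 d |
| dawn | 0.25 M | 0.0250 M | 1.8 mM | 80 °C |  | 2.5 d |

| run | time / d | target / % | substrate / % |
|---|---|---|---|
| north-west | 1.25 | 0 | 84.6 |
| north-west | 3.00 | 0.3 | 85.0 |
| north-west | 8.00 | 1.2 | 86.8 |
| north-west | 15.0 | 4.6 | 83.8 |
| north-east | 0.500 | 0.1 | 83.8 |
| north-east | 1.04 | 0.7 | 83.3 |
| north-east | 2.50 | 3.9 | 81.3 |
| north-east | 6.00 | 22.0 | 63.0 |

(scatter of a reading: 1 percentage point)

1. which flask leads in amount of target, in percent of the substrate and other conformer together charged ("all alike" within 1.5 percentage points) (summer / midnight / winter / dawn / all alike)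
2. how much target is there at the end, in percent of the substrate and other conformer together charged: summer
3. how much target is there at the end, in percent of the substrate and other conformer together charged: midnight
4. how much target is there at the end, in percent of the substrate and other conformer together charged: winter
5. how much target is there at the end, in percent of the substrate and other conformer together charged: dawn

- in a conversion other conformer counts as not yet reacted

North-east gives 12.8 d for what I call the induction time τ, the time divided by the square root of target as a fraction of the charge. North-west gives 69.9 d, a rough reading with a scatter of 1 percentage point on 4.6 %. That is a factor f of 5.47. I take percentages as independent of the charge and extend ln τ straight with temperature, which gives 3.58 d at 110 °C. Letting the substrate shrink, the fraction of target is one minus the exponential of minus the square of t/τ. So midnight reaches 38.6 %, winter 3.75 % and dawn 0.298 %.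

Summer has two extreme versions. If cooling at 40 h froze the flask, it would end at 19.5 %; if cooling changed nothing, it would end at 38.6 %. I expect it between them: in my picture the catalyst already awake stays and goes on turning over at 80 °C. By the doubling rule the rate at the change is 0.210 d⁻¹. In my picture the inverse square of τ is waking times turnover, and the runs give me the product, not its parts, so I guess that turnover changes by the factor f between 75 °C and 95 °C, which slows it 12.8-fold on cooling. The gain is then 1.4 points, and summer ends near 20.9 %, closer to the frozen end.

The forecast names midnight as leader, with 16 % for summer, 28 % for midnight, 4.5 % for winter and 0.6 % for dawn, and says that after cooling summer “then barely moves”.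

The flasks give 23.3 % for summer, 37.7 % for midnight, 4.65 % for winter and 0.312 % for dawn, so midnight leads.

    free catalyst + target → spent catalyst (k = 0.0527 M⁻¹ h⁻¹, Ea = 88.0 kJ mol⁻¹)
    substrate + free catalyst → free catalyst + target (k = 23.7 M⁻¹ h⁻¹, Ea = 80.0 kJ mol⁻¹)
    precatalyst → free catalyst (k = 0.0101 h⁻¹, Ea = 122 kJ mol⁻¹)
    free catalyst + other conformer → free catalyst + isomer of the product (k = 28.1 M⁻¹ h⁻¹, Ea = 87.0 kJ mol⁻¹)
    substrate ⇌ other conformer (K = 0.208, k = 0.0923 h⁻¹, Ea = 130 kJ mol⁻¹, ΔH = 13.0 kJ mol⁻¹)
    (constants at 110 °C)

Summer held 32.1 % of its catalyst free at 1.67 d and 32.4 % at 2.50 d, while target went from 21.3 % to 23.3 %. Put to use again, τ gives 19.5 % for summer at that change of temperature. On the midnight recipe read at 25 h, it gives 8.12 %, and that flask stands at 9.62 %.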